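**Plan**

Rings: A = formyl/enal benzene, B = its dioxane, C = central benzene, D = second dioxane, E = catechol ring.
- Cuts: (i) the enal C=C, back to the ring A aldehyde; (ii) both C–O bonds of the cis ring D, back to an ortho-iodophenol on ring C and a (2S,3S)-aryl glycidyl ether; (iii) the C2–C3 bond of the trans ring B, back to an achiral ring A diether with an O–CH2–CHO arm on the para oxygen and a para-silyloxybenzyl group on the meta oxygen.
- Forward order: ring A diether → ring B by oxidative C–C ring closure → iodination of ring C → ring D by epoxide opening and copper-catalysed O-arylation → enal → deallylation.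
- Enabling feature: C3 of ring B is benzylic to ring C and flanked by ring oxygen O4. The para oxygen of ring C (later O1 of ring D) lets DDQ turn that CH2 into an O-aryl oxocarbenium ion. C2 of ring B is the alpha carbon of an aldehyde (the latent CH2OH) and becomes a chiral enamine nucleophile.
- Stereochemistry: C2/C3 of ring B from the (S)-diphenylprolinol silyl ether catalyst and a trans-selective half-chair closure. C2/C3 of ring D from Sharpless epoxidation with L-(+)-tartrate, one SN2 inversion and one retentive closure (cis).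

Key step: step 4

Remark: from the given SMILES, ring B is read as trans-(2S,3S) and ring D as cis-(2R,3S) (benzodioxine numbering, O1 para to the carbon substituent on the fused benzene ring).
Assumption: [4-(tert-butyldimethylsilyloxy)phenyl]methanol is taken as a catalogue compound. The sense of induction in step 4 follows the usual steric shielding model for the catalyst.

**Route**

Step 1
Reactants: 1 3,4-dihydroxybenzaldehyde; 2 allyl bromide
Product: 3 4-(allyloxy)-3-hydroxybenzaldehyde
Conditions: allyl bromide (1.0 equiv), NaHCO3, NaI (cat.), DMF, 40 °C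
Reagents that add atoms: none
Why: Williamson etherification in which the 4-hydroxyl, para to the formyl group, is much the more acidic, so with NaHCO3 only this phenoxide forms and the allyl group (the future C2 and CH2OH carbons of ring B) goes on the para oxygen.

Step 2
Reactants: 3 4-(allyloxy)-3-hydroxybenzaldehyde; 4 [4-(tert-butyldimethylsilyloxy)phenyl]methanol
Product: 5 4-(allyloxy)-3-{[4-(tert-butyldimethylsilyloxy)benzyl]oxy}benzaldehyde
Conditions: PPh3, DIAD, THF, 0 °C to rt
Reagents that add atoms: none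
Why: Mitsunobu etherification, in which the remaining phenol is alkylated by the activated primary benzylic alcohol under neutral conditions that leave the aryl silyl ether and the aldehyde untouched.

Step 3
Reactants: 5 4-(allyloxy)-3-{[4-(tert-butyldimethylsilyloxy)benzyl]oxy}benzaldehyde
Product: 6 2-(2-{[4-(tert-butyldimethylsilyloxy)benzyl]oxy}-4-formylphenoxy)acetaldehyde
Conditions: OsO4 (cat.), NaIO4, 2,6-lutidine, dioxane/H2O, rt
Reagents that add atoms: OsO4 O=[Os](=O)(=O)=O (oxygen carrier); NaIO4 [Na+].[O-]I(=O)(=O)=O (terminal oxidant, source of the aldehyde oxygen)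
Why: Lemieux–Johnson oxidation, in which OsO4 dihydroxylates the only alkene and NaIO4 cleaves the diol to the aryloxyacetaldehyde, the buffered medium sparing the silyl and benzyl ethers.

Step 4
Reactants: 6 2-(2-{[4-(tert-butyldimethylsilyloxy)benzyl]oxy}-4-formylphenoxy)acetaldehyde
Product: 9 (2S,3S)-3-[4-(tert-butyldimethylsilyloxy)phenyl]-2-(hydroxymethyl)-2,3-dihydro-1,4-benzodioxine-6-carbaldehyde, via oxocarbenium ion pair 7 (not isolated), via trans-dialdehyde 8 (not isolated)
Conditions: DDQ (1.05 equiv), CH2Cl2/MeNO2, 0 °C; then (S)-2-[diphenyl(trimethylsilyloxy)methyl]pyrrolidine (20 mol %), −30 °C; then NaBH4, EtOH, −78 °C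
Reagents that add atoms: none
Why: Proposed new method: DDQ abstracts hydride from the ArO–CH2–Ar methylene of 6, the only C–H that is both benzylic to the donor ring C (para-silyloxy) and alpha to an ether oxygen, to give the O-aryl oxocarbenium ion 7; the pyrrolidine then condenses with the aliphatic aldehyde, the E-enamine carbon adds to the cationic carbon, hydrolysis frees catalyst and 8, and cold NaBH4 reduces the more electrophilic aliphatic aldehyde. The closest known reaction type is the amine-catalysed enantioselective alpha-alkylation of aldehydes with DDQ-generated benzylic or oxocarbenium cations (oxidative cross-dehydrogenative coupling with benzylic ethers), together with the enamine 1,6-addition to para-quinone methides, both known only between two molecules. Ring B closes in a 6-(enolexo)-endo-trig mode, the enamine carbon attacking the ring-embedded C=O+ bond. C2 is controlled by the catalyst, whose CPh2(OSiMe3) group shields one face of the s-trans E-enamine so that the (R)-aldehyde centre of 8 results (S after reduction, by a change of priorities only); C3 is controlled by the half-chair transition state, in which the aryl group of the (E)-oxocarbenium ion and the enamine carbon both lie pseudo-equatorial, which gives the trans ring. The step needs chemoselective oxidation (ring A is deactivated by its formyl group and the substrate holds no second electron-rich benzylic C–H), enantiofacial control (catalyst) and chemoselective reduction (alpha-aryloxy alkyl aldehyde against a donor-substituted aryl aldehyde at −78 °C), and the immediate reduction also protects the enolisable C2 centre from epimerisation.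

Step 5
Reactants: 9 (2S,3S)-3-[4-(tert-butyldimethylsilyloxy)phenyl]-2-(hydroxymethyl)-2,3-dihydro-1,4-benzodioxine-6-carbaldehyde
Product: 10 (2S,3S)-2-(hydroxymethyl)-3-(4-hydroxyphenyl)-2,3-dihydro-1,4-benzodioxine-6-carbaldehyde
Conditions: Bu4NF, AcOH, THF, 0 °C
Reagents that add atoms: none
Why: Fluoride-induced desilylation of the aryl silyl ether under buffered conditions; the trans ring B is the thermodynamic isomer and its C2 centre cannot epimerise, so the free para-phenol poses no stereochemical risk.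

Step 6
Reactants: 10 (2S,3S)-2-(hydroxymethyl)-3-(4-hydroxyphenyl)-2,3-dihydro-1,4-benzodioxine-6-carbaldehyde
Product: 11 (2S,3S)-3-(4-hydroxy-3-iodophenyl)-2-(hydroxymethyl)-2,3-dihydro-1,4-benzodioxine-6-carbaldehyde
Conditions: NIS (1.0 equiv), TsOH (cat.), MeCN, 0 °C
Reagents that add atoms: N-iodosuccinimide O=C1CCC(=O)N1I
Why: Electrophilic aromatic iodination in which the phenol ring C is the only activated arene (ring A carries the formyl group), its para position is blocked and its two ortho positions are equivalent, so one equivalent should give a single mono-iodide.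

Step 7
Reactants: 12 ethyl (E)-3-(3,4-dihydroxyphenyl)prop-2-enoate (ethyl caffeate); 2 allyl bromide
Product: 13 ethyl (E)-3-[3,4-bis(allyloxy)phenyl]prop-2-enoate
Conditions: allyl bromide (2.4 equiv in all), K2CO3 (3 equiv), DMF, 50 °C
Reagents that add atoms: allyl bromide C=CCBr (the second equivalent, which alkylates the second phenol oxygen)
Why: Twofold Williamson etherification in which each phenoxide takes up one allyl group from one equivalent of allyl bromide; allyl ethers are chosen because they survive the basic and copper-catalysed steps and come off at the end under neutral conditions.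

Step 8
Reactants: 13 ethyl (E)-3-[3,4-bis(allyloxy)phenyl]prop-2-enoate
Product: 14 (E)-3-[3,4-bis(allyloxy)phenyl]prop-2-en-1-ol
Conditions: iBu2AlH, CH2Cl2, −78 °C
Reagents that add atoms: none
Why: 1,2-Reduction of the conjugated ester by iBu2AlH to the (E)-allylic alcohol, with the allyl ethers inert.

Step 9
Reactants: 14 (E)-3-[3,4-bis(allyloxy)phenyl]prop-2-en-1-ol
Product: 15 [(2S,3S)-3-[3,4-bis(allyloxy)phenyl]oxiran-2-yl]methanol
Conditions: Ti(OiPr)4 (cat.), L-(+)-diisopropyl tartrate (cat.), tBuOOH, 4 Å MS, CH2Cl2, −20 °C; basic work-up, used at once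
Reagents that add atoms: tert-butyl hydroperoxide CC(C)(C)OO
Why: Sharpless asymmetric epoxidation, in which the Ti–tartrate catalyst epoxidises only the allylic alcohol alkene and the L-(+)-tartrate delivers oxygen to the face that gives the (2S,3S)-epoxy alcohol, the source of both stereocentres of ring D.

Step 10
Reactants: 15 [(2S,3S)-3-[3,4-bis(allyloxy)phenyl]oxiran-2-yl]methanol
Product: 16 {[(2S,3S)-3-[3,4-bis(allyloxy)phenyl]oxiran-2-yl]methoxy}tri(propan-2-yl)silane
Conditions: iPr3SiCl, imidazole, DMF, 0 °C to rt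
Reagents that add atoms: chlorotri(propan-2-yl)silane CC(C)[Si](Cl)(C(C)C)C(C)C
Why: Silylation of the primary alcohol blocks Payne rearrangement in the next step and keeps this oxygen out of the later ring closure, the bulky silyl group resisting 1,2-migration.

Step 11
Reactants: 11 (2S,3S)-3-(4-hydroxy-3-iodophenyl)-2-(hydroxymethyl)-2,3-dihydro-1,4-benzodioxine-6-carbaldehyde; 16 {[(2S,3S)-3-[3,4-bis(allyloxy)phenyl]oxiran-2-yl]methoxy}tri(propan-2-yl)silane
Product: 17 (2S,3S)-3-[4-({(1R,2S)-1-[3,4-bis(allyloxy)phenyl]-2-hydroxy-3-[(triisopropylsilyl)oxy]propyl}oxy)-3-iodophenyl]-2-(hydroxymethyl)-2,3-dihydro-1,4-benzodioxine-6-carbaldehyde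
Conditions: Cs2CO3, DMF, 70 °C
Reagents that add atoms: none
Why: Base-mediated epoxide opening in which the caesium phenoxide attacks the benzylic epoxide carbon (activated by ring E, and less hindered than the carbon next to CH2OSi) by SN2 with inversion, giving the (1R,2S) anti aryloxy alcohol, while the alcohols are not deprotonated by the carbonate.

Step 12
Reactants: 17 (2S,3S)-3-[4-({(1R,2S)-1-[3,4-bis(allyloxy)phenyl]-2-hydroxy-3-[(triisopropylsilyl)oxy]propyl}oxy)-3-iodophenyl]-2-(hydroxymethyl)-2,3-dihydro-1,4-benzodioxine-6-carbaldehyde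
Product: 18 (2S,3S)-3-[(2R,3S)-2-[3,4-bis(allyloxy)phenyl]-3-{[(triisopropylsilyl)oxy]methyl}-2,3-dihydro-1,4-benzodioxin-6-yl]-2-(hydroxymethyl)-2,3-dihydro-1,4-benzodioxine-6-carbaldehyde
Conditions: CuI (cat.), 1,10-phenanthroline, Cs2CO3, toluene, 100 °C
Reagents that add atoms: none
Why: Intramolecular Ullmann O-arylation, in which the copper–phenanthroline catalyst joins the secondary alkoxide to the ortho iodide in a six-membered closure without breaking a bond at either stereocentre, so the anti open chain becomes the cis ring D.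

Step 13
Reactants: 18 (2S,3S)-3-[(2R,3S)-2-[3,4-bis(allyloxy)phenyl]-3-{[(triisopropylsilyl)oxy]methyl}-2,3-dihydro-1,4-benzodioxin-6-yl]-2-(hydroxymethyl)-2,3-dihydro-1,4-benzodioxine-6-carbaldehyde
Product: 19 (2S,3S)-3-[(2R,3S)-2-[3,4-bis(allyloxy)phenyl]-3-(hydroxymethyl)-2,3-dihydro-1,4-benzodioxin-6-yl]-2-(hydroxymethyl)-2,3-dihydro-1,4-benzodioxine-6-carbaldehyde
Conditions: Bu4NF, AcOH, THF, rt
Reagents that add atoms: none
Why: Buffered fluoride removes the primary silyl ether, and the near-neutral medium protects the cis ring D, whose benzylic C–O bond is sensitive to acid.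

Step 14
Reactants: 19 (2S,3S)-3-[(2R,3S)-2-[3,4-bis(allyloxy)phenyl]-3-(hydroxymethyl)-2,3-dihydro-1,4-benzodioxin-6-yl]-2-(hydroxymethyl)-2,3-dihydro-1,4-benzodioxine-6-carbaldehyde; 20 (triphenylphosphoranylidene)acetaldehyde
Product: 21 (E)-3-[(2S,3S)-3-[(2R,3S)-2-[3,4-bis(allyloxy)phenyl]-3-(hydroxymethyl)-2,3-dihydro-1,4-benzodioxin-6-yl]-2-(hydroxymethyl)-2,3-dihydro-1,4-benzodioxin-6-yl]prop-2-enal
Conditions: toluene, 80 °C
Reagents that add atoms: none
Why: Wittig reaction with a stabilised formyl-substituted ylide converts the aryl aldehyde into the enal, E geometry following from the reversible addition of stabilised ylides, and free hydroxyls are tolerated.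

Step 15
Reactants: 21 (E)-3-[(2S,3S)-3-[(2R,3S)-2-[3,4-bis(allyloxy)phenyl]-3-(hydroxymethyl)-2,3-dihydro-1,4-benzodioxin-6-yl]-2-(hydroxymethyl)-2,3-dihydro-1,4-benzodioxin-6-yl]prop-2-enal
Product: 22 (E)-3-[(2S,3S)-3-[(2R,3S)-2-(3,4-dihydroxyphenyl)-3-(hydroxymethyl)-2,3-dihydro-1,4-benzodioxin-6-yl]-2-(hydroxymethyl)-2,3-dihydro-1,4-benzodioxin-6-yl]prop-2-enal (CNP0302404.1)
Conditions: Pd(PPh3)4 (cat.), N-methylaniline, degassed THF, rt
Reagents that add atoms: none
Why: Tsuji–Trost-type deallylation, in which Pd(PPh3)4 ionises the two aryl allyl ethers and the weakly basic N-methylaniline traps the allyl groups, so the catechol is released under neutral conditions that should neither open ring D through a para-quinone methide nor add to the enal.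

**Compound list**

1 | 3,4-dihydroxybenzaldehyde | O=Cc1ccc(O)c(O)c1 | starting material
2 | allyl bromide | C=CCBr | starting material
3 | 4-(allyloxy)-3-hydroxybenzaldehyde | O=Cc1ccc(OCC=C)c(O)c1 | intermediate
4 | [4-(tert-butyldimethylsilyloxy)phenyl]methanol | OCc1ccc(O[Si](C)(C)C(C)(C)C)cc1 | starting material
5 | 4-(allyloxy)-3-{[4-(tert-butyldimethylsilyloxy)benzyl]oxy}benzaldehyde | O=Cc1ccc(OCC=C)c(OCc2ccc(O[Si](C)(C)C(C)(C)C)cc2)c1 | intermediate
6 | 2-(2-{[4-(tert-butyldimethylsilyloxy)benzyl]oxy}-4-formylphenoxy)acetaldehyde | O=CCOc1ccc(C=O)cc1OCc1ccc(O[Si](C)(C)C(C)(C)C)cc1 | intermediate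
7 | {[4-(tert-butyldimethylsilyloxy)phenyl]methylidene}[5-formyl-2-(2-oxoethoxy)phenyl]oxonium 2,3-dichloro-5,6-dicyano-4-hydroxyphenolate (oxocarbenium ion pair) | O=CCOc1ccc(C=O)cc1[O+]=Cc1ccc(O[Si](C)(C)C(C)(C)C)cc1.[O-]c1c(Cl)c(Cl)c(O)c(C#N)c1C#N | intermediate (not isolated)
8 | (2R,3S)-3-[4-(tert-butyldimethylsilyloxy)phenyl]-2,3-dihydro-1,4-benzodioxine-2,6-dicarbaldehyde (trans) | O=Cc1ccc2c(c1)O[C@@H](c1ccc(O[Si](C)(C)C(C)(C)C)cc1)[C@H](C=O)O2 | intermediate (not isolated)
9 | (2S,3S)-3-[4-(tert-butyldimethylsilyloxy)phenyl]-2-(hydroxymethyl)-2,3-dihydro-1,4-benzodioxine-6-carbaldehyde | O=Cc1ccc2c(c1)O[C@@H](c1ccc(O[Si](C)(C)C(C)(C)C)cc1)[C@H](CO)O2 | intermediate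
10 | (2S,3S)-2-(hydroxymethyl)-3-(4-hydroxyphenyl)-2,3-dihydro-1,4-benzodioxine-6-carbaldehyde | O=Cc1ccc2c(c1)O[C@@H](c1ccc(O)cc1)[C@H](CO)O2 | intermediate
11 | (2S,3S)-3-(4-hydroxy-3-iodophenyl)-2-(hydroxymethyl)-2,3-dihydro-1,4-benzodioxine-6-carbaldehyde | O=Cc1ccc2c(c1)O[C@@H](c1ccc(O)c(I)c1)[C@H](CO)O2 | intermediate
12 | ethyl (E)-3-(3,4-dihydroxyphenyl)prop-2-enoate | CCOC(=O)/C=C/c1ccc(O)c(O)c1 | starting material
13 | ethyl (E)-3-[3,4-bis(allyloxy)phenyl]prop-2-enoate | CCOC(=O)/C=C/c1ccc(OCC=C)c(OCC=C)c1 | intermediate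
14 | (E)-3-[3,4-bis(allyloxy)phenyl]prop-2-en-1-ol | OC/C=C/c1ccc(OCC=C)c(OCC=C)c1 | intermediate
15 | [(2S,3S)-3-[3,4-bis(allyloxy)phenyl]oxiran-2-yl]methanol | OC[C@@H]1O[C@H]1c1ccc(OCC=C)c(OCC=C)c1 | intermediate
16 | {[(2S,3S)-3-[3,4-bis(allyloxy)phenyl]oxiran-2-yl]methoxy}tri(propan-2-yl)silane | CC(C)[Si](OC[C@@H]1O[C@H]1c1ccc(OCC=C)c(OCC=C)c1)(C(C)C)C(C)C | intermediate
17 | (2S,3S)-3-[4-({(1R,2S)-1-[3,4-bis(allyloxy)phenyl]-2-hydroxy-3-[(triisopropylsilyl)oxy]propyl}oxy)-3-iodophenyl]-2-(hydroxymethyl)-2,3-dihydro-1,4-benzodioxine-6-carbaldehyde | O=Cc1ccc2c(c1)O[C@@H](c1ccc(O[C@H](c3ccc(OCC=C)c(OCC=C)c3)[C@@H](O)CO[Si](C(C)C)(C(C)C)C(C)C)c(I)c1)[C@H](CO)O2 | intermediate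
18 | (2S,3S)-3-[(2R,3S)-2-[3,4-bis(allyloxy)phenyl]-3-{[(triisopropylsilyl)oxy]methyl}-2,3-dihydro-1,4-benzodioxin-6-yl]-2-(hydroxymethyl)-2,3-dihydro-1,4-benzodioxine-6-carbaldehyde | O=Cc1ccc2c(c1)O[C@@H](c1ccc3c(c1)O[C@@H](CO[Si](C(C)C)(C(C)C)C(C)C)[C@@H](c1ccc(OCC=C)c(OCC=C)c1)O3)[C@H](CO)O2 | intermediate
19 | (2S,3S)-3-[(2R,3S)-2-[3,4-bis(allyloxy)phenyl]-3-(hydroxymethyl)-2,3-dihydro-1,4-benzodioxin-6-yl]-2-(hydroxymethyl)-2,3-dihydro-1,4-benzodioxine-6-carbaldehyde | O=Cc1ccc2c(c1)O[C@@H](c1ccc3c(c1)O[C@@H](CO)[C@@H](c1ccc(OCC=C)c(OCC=C)c1)O3)[C@H](CO)O2 | intermediate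
20 | (triphenylphosphoranylidene)acetaldehyde | O=CC=P(c1ccccc1)(c1ccccc1)c1ccccc1 | starting material
21 | (E)-3-[(2S,3S)-3-[(2R,3S)-2-[3,4-bis(allyloxy)phenyl]-3-(hydroxymethyl)-2,3-dihydro-1,4-benzodioxin-6-yl]-2-(hydroxymethyl)-2,3-dihydro-1,4-benzodioxin-6-yl]prop-2-enal | O=C/C=C/c1ccc2c(c1)O[C@@H](c1ccc3c(c1)O[C@@H](CO)[C@@H](c1ccc(OCC=C)c(OCC=C)c1)O3)[C@H](CO)O2 | intermediate
22 | (E)-3-[(2S,3S)-3-[(2R,3S)-2-(3,4-dihydroxyphenyl)-3-(hydroxymethyl)-2,3-dihydro-1,4-benzodioxin-6-yl]-2-(hydroxymethyl)-2,3-dihydro-1,4-benzodioxin-6-yl]prop-2-enal | O=C/C=C/c1ccc2c(c1)O[C@@H](c1ccc3c(c1)O[C@@H](CO)[C@@H](c1ccc(O)c(O)c1)O3)[C@H](CO)O2 | target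

**Count and risks**

Total steps: 15. Longest linear sequence: 11 steps (steps 1–6 and 11–15).

Steps most likely to fail:

1. Step 4 (new method). Possible failure processes:
   - hydrolytic loss of the benzyl group from the oxocarbenium ion, as in an oxidative benzyl ether cleavage;
   - uncatalysed cyclisation through the enol, which would erode enantiomeric purity;
   - poor facial selectivity at the cationic carbon;
   - incomplete discrimination between the two aldehydes in the reduction.
   
   Partial loss of the aryl silyl group would be harmless, since step 5 removes it anyway.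
   
   Fallback (known chemistry, sets out from 1, comes back at 10): 1 and purchased (E)-4-(3-hydroxyprop-1-en-1-yl)phenol (OC/C=C/c1ccc(O)cc1) are joined by Ag2CO3-mediated oxidative coupling in acetone/benzene at 55 °C. The beta carbon of the cinnamyl radical bonds to the more acidic para oxygen of 1, and the quinone methide is closed by the meta hydroxyl to the thermodynamically favoured trans ring. This should give the racemic trans-2-(hydroxymethyl)-3-(4-hydroxyphenyl)-2,3-dihydro-1,4-benzodioxine-6-carbaldehyde F1. Preparative chromatography on a chiral stationary phase then supplies the (2S,3S)-enantiomer 10, and the route continues at step 6.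

2. Step 9. Possible failure process: Lewis-acid-induced opening or oligomerisation of the electron-rich aryl epoxide during the titanium-catalysed epoxidation or its work-up.
   
   Fallback (sets out from 14, comes back at 16): 14 is silylated first (iPr3SiCl, imidazole) to {[(E)-3-[3,4-bis(allyloxy)phenyl]prop-2-en-1-yl]oxy}tri(propan-2-yl)silane F2. Shi epoxidation of F2 with KHSO5 and the L-fructose-derived (enantiomeric) ketone catalyst, buffered at pH 10.5 with K2CO3 in MeCN/dimethoxymethane/H2O at 0 °C, should give 16 directly. The medium is never acidic, the ketone of this series delivers the (S,S) epoxide from trans aryl alkenes, and the terminal alkenes of the allyl ethers are poor substrates for the dioxirane.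

3. Step 14. Possible failure process: slow olefination of the donor-substituted aldehyde, together with a second olefination of the product enal (over-homologation to the dienal).
   
   Fallback (sets out from 19, comes back at 21): Horner–Wadsworth–Emmons reaction of 19 with triethyl phosphonoacetate (LiCl, DBU, MeCN) should give ethyl (E)-3-[(2S,3S)-3-[(2R,3S)-2-[3,4-bis(allyloxy)phenyl]-3-(hydroxymethyl)-2,3-dihydro-1,4-benzodioxin-6-yl]-2-(hydroxymethyl)-2,3-dihydro-1,4-benzodioxin-6-yl]prop-2-enoate F3. iBu2AlH at −78 °C reduces it to the triol (E)-3-[(2S,3S)-3-[(2R,3S)-2-[3,4-bis(allyloxy)phenyl]-3-(hydroxymethyl)-2,3-dihydro-1,4-benzodioxin-6-yl]-2-(hydroxymethyl)-2,3-dihydro-1,4-benzodioxin-6-yl]prop-2-en-1-ol F4. MnO2 in CH2Cl2 then oxidises only the allylic hydroxyl to give 21.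

Further compounds
F1 | step 4 | racemic trans-2-(hydroxymethyl)-3-(4-hydroxyphenyl)-2,3-dihydro-1,4-benzodioxine-6-carbaldehyde (1:1 mixture of the (2S,3S) and (2R,3R) enantiomers) | O=Cc1ccc2c(c1)O[C@@H](c1ccc(O)cc1)[C@H](CO)O2.O=Cc1ccc2c(c1)O[C@H](c1ccc(O)cc1)[C@@H](CO)O2
F2 | step 9 | {[(E)-3-[3,4-bis(allyloxy)phenyl]prop-2-en-1-yl]oxy}tri(propan-2-yl)silane | CC(C)[Si](OC/C=C/c1ccc(OCC=C)c(OCC=C)c1)(C(C)C)C(C)C
F3 | step 14 | ethyl (E)-3-[(2S,3S)-3-[(2R,3S)-2-[3,4-bis(allyloxy)phenyl]-3-(hydroxymethyl)-2,3-dihydro-1,4-benzodioxin-6-yl]-2-(hydroxymethyl)-2,3-dihydro-1,4-benzodioxin-6-yl]prop-2-enoate | CCOC(=O)/C=C/c1ccc2c(c1)O[C@@H](c1ccc3c(c1)O[C@@H](CO)[C@@H](c1ccc(OCC=C)c(OCC=C)c1)O3)[C@H](CO)O2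
F4 | step 14 | (E)-3-[(2S,3S)-3-[(2R,3S)-2-[3,4-bis(allyloxy)phenyl]-3-(hydroxymethyl)-2,3-dihydro-1,4-benzodioxin-6-yl]-2-(hydroxymethyl)-2,3-dihydro-1,4-benzodioxin-6-yl]prop-2-en-1-ol | OC/C=C/c1ccc2c(c1)O[C@@H](c1ccc3c(c1)O[C@@H](CO)[C@@H](c1ccc(OCC=C)c(OCC=C)c1)O3)[C@H](CO)O2
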